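## Retrosynthetic overview

- The strategy rests on C3 of the dihydropyran ring (ring C). It is the only stereocentre, it carries ring B, and it sits next to benzylic C4. With C4 as a ketone, C3–H is an enolisable, doubly activated proton. The C4 oxygen can be stripped afterwards because O1 (ortho) and O7 (para) on ring A activate that benzylic carbon.
- The isoflavan comes from a cis-(3S,4S)-isoflavan-4-ol by one hydrogenolysis that removes C4–OH and both O-benzyl groups. The carbinol comes from the racemic isoflavanone by Ru-catalysed transfer hydrogenation with dynamic kinetic resolution.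
- The isoflavanone is cut at C3–C1' (Pd-catalysed ketone α-arylation) into 7-benzyloxy-8-methoxychroman-4-one and a fully oxygenated ring-B bromide.
- Ring order: ring C is closed first on ring A (Friedel–Crafts C4–C4a bond, then O1–C2 closure). Ring B then arrives intact, and no ring forms afterwards.
- The bromide comes from 2-hydroxy-3,4-dimethoxybenzaldehyde by O-benzylation, Baeyer–Villiger oxidation, phenol-directed bromination and O-methylation.

Key step: step 9

Remark on the chemistry: the (S,S)-configured Ru catalyst is assumed, by analogy with simple aryl alkyl ketones and chroman-4-one, to give the 4S carbinol. If the assignment of the carbinol shows the opposite sense, the (R,R) catalyst is used and nothing else changes.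

## Route

Step 1
Reactants: 1 2-methoxyresorcinol (2-methoxybenzene-1,3-diol); 2 3-chloropropanoic acid
Product: 3 3-chloro-1-(2,4-dihydroxy-3-methoxyphenyl)propan-1-one
Conditions: TfOH (4 equiv, neat), 80 °C, 1 h; ice quench, EtOAc extraction
Reagents that add atoms: none
Why: Friedel–Crafts acylation through the acylium or mixed-anhydride species that triflic acid generates from the free acid; the two reactive ring positions of 1 (each ortho to one OH and para to the other) are related by symmetry, so one regioisomer should form, the new ketone shuts off a second acylation, and the non-nucleophilic medium leaves the aryl methyl ether and the primary chloride alone.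

Step 2
Reactants: 3 3-chloro-1-(2,4-dihydroxy-3-methoxyphenyl)propan-1-one
Product: 4 7-hydroxy-8-methoxychroman-4-one
Conditions: 2 M aq NaOH, 0 °C to rt, 2 h; then 2 M H2SO4 to pH 2–3
Reagents that add atoms: none
Why: Intramolecular Williamson-type etherification (direct 6-exo-tet displacement, or E1cB loss of HCl followed by 6-endo oxa-Michael addition, both giving the same product) in which only the phenoxide ortho to the carbonyl can reach the terminal carbon, so the O1–C2 bond closes ring C and the remote phenol remains as the 7-OH beside the 8-OMe.

Step 3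
Reactants: 4 7-hydroxy-8-methoxychroman-4-one
Product: 5 7-benzyloxy-8-methoxychroman-4-one
Conditions: BnBr (1.1 equiv), K2CO3 (1.5 equiv), acetone, reflux
Reagents that add atoms: benzyl bromide BrCc1ccccc1
Why: Williamson etherification of the only phenol present, under a carbonate base too weak to damage the chromanone, installing a group that tolerates the Pd(0)/base and Ru–H steps and leaves in the final hydrogenolysis.

Step 4
Reactants: 6 2-hydroxy-3,4-dimethoxybenzaldehyde
Product: 7 2-benzyloxy-3,4-dimethoxybenzaldehyde
Conditions: BnBr (1.2 equiv), K2CO3 (2 equiv), DMF, 60 °C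
Reagents that add atoms: benzyl bromide BrCc1ccccc1
Why: Williamson etherification; the hydroxyl is hydrogen-bonded to the aldehyde and flanked by OMe, hence the dipolar solvent and gentle heating, and the benzyl group marks this oxygen as the future free 3'-OH.

Step 5
Reactants: 7 2-benzyloxy-3,4-dimethoxybenzaldehyde
Product: 9 2-benzyloxy-3,4-dimethoxyphenol, via aryl formate 8 (not isolated)
Conditions: mCPBA (1.3 equiv), CH2Cl2, 0 °C to rt; crude formate, K2CO3 (0.2 equiv), MeOH, 0 °C to rt, N2
Reagents that add atoms: mCPBA OOC(=O)c1cccc(Cl)c1
Why: Baeyer–Villiger oxidation of an electron-rich benzaldehyde (Dakin-type outcome): in the Criegee adduct the aryl group with ortho and para oxygen donors migrates in preference to hydride, and the formate is transesterified by methanol under catalytic base, so the formyl carbon is lost and its ring carbon becomes the future C2'–O carbon.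

Step 6
Reactants: 9 2-benzyloxy-3,4-dimethoxyphenol
Product: 10 2-benzyloxy-6-bromo-3,4-dimethoxyphenol
Conditions: NBS (1.0 equiv), CH2Cl2, −78 to 0 °C, dark
Reagents that add atoms: N-bromosuccinimide O=C1CCC(=O)N1Br
Why: Electrophilic aromatic bromination steered by the free phenol: in a non-polar solvent at low temperature NBS reacts through the phenol much faster than through anisole-type activation, and the para and one ortho position are occupied, so bromine should enter C6 (ortho to OH, para to the 3-OMe) rather than C5; the assignment has to be made on 10 itself, where only the wanted isomer has its lone aryl H beside an OMe group and should show that NOE, because after O-methylation both regioisomers would place that H beside exactly one OMe.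

Step 7
Reactants: 10 2-benzyloxy-6-bromo-3,4-dimethoxyphenol
Product: 11 1-bromo-3-benzyloxy-2,4,5-trimethoxybenzene
Conditions: MeI (1.5 equiv), K2CO3 (2 equiv), DMF, rt to 40 °C
Reagents that add atoms: iodomethane CI
Why: Williamson O-methylation of a phenol that is flanked on both sides but acidified by the ortho bromine, the small electrophile in DMF coping with the crowding and completing the 2',4',5'-trimethoxy-3'-benzyloxy pattern of ring B.

Step 8
Reactants: 5 7-benzyloxy-8-methoxychroman-4-one (1.2 equiv); 11 1-bromo-3-benzyloxy-2,4,5-trimethoxybenzene
Product: 12 rac-7-benzyloxy-3-(3-benzyloxy-2,4,5-trimethoxyphenyl)-8-methoxychroman-4-one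
Conditions: Pd2(dba)3 (2.5 mol %), XPhos (10 mol %), K3PO4 (2.5 equiv), toluene, 90 °C, Ar
Reagents that add atoms: none
Why: Pd-catalysed ketone α-arylation (Buchwald–Hartwig type, known for chroman-4-ones): the bulky electron-rich biaryl phosphine enables oxidative addition of the ortho-substituted, oxygen-rich bromide and reductive elimination from the Pd enolate, the sparingly soluble phosphate keeps the enolate concentration low so that retro-oxa-Michael opening of ring C is held back, the more acidic product rests as a hindered enolate that resists a second arylation, and C3 is deliberately formed racemic.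

Step 9
Reactants: 12 rac-7-benzyloxy-3-(3-benzyloxy-2,4,5-trimethoxyphenyl)-8-methoxychroman-4-one
Product: 13 cis-(3S,4S)-7-benzyloxy-3-(3-benzyloxy-2,4,5-trimethoxyphenyl)-8-methoxychroman-4-ol
Conditions: RuCl(p-cymene)[(S,S)-TsDPEN] (5 mol %), HCO2H (5 equiv), Et3N (8 equiv), EtOAc, 40 °C
Reagents that add atoms: none
Why: Noyori–Ikariya asymmetric transfer hydrogenation run as a dynamic kinetic resolution, a reaction type established for 3-arylchroman-4-ones and related α-aryl benzo-fused ketones: the Ru–H/N–H species formed from formate passes hydride to C4 and a proton to the carbonyl oxygen in a concerted outer-sphere six-membered transition state. No ring closes and no C–C bond forms, the only new skeletal bond being C4–H. C4 is controlled by the catalyst, whose η6-arene engages the fused ring A through a CH/π contact so that the (S,S)-diamine should open the carbonyl face that leads to 4S. C3 is controlled by matching of substrate and catalyst, since hydride must arrive anti to the C3 aryl group and only the (3S)-ketone offers that trajectory on the favoured face, which makes the carbinol cis (OH and aryl on the same side). The step therefore needs face selectivity, cis selectivity and epimerisation faster than reduction; the last is secured by C3–H being α to the aryl ketone and benzylic to ring B, so that the excess Et3N equilibrates the two enantiomers of 12 through the enol, while the O1 and 7-O donors make C4 a sluggish hydride acceptor. The relative configuration should be checked by the small H3–H4 coupling expected for the cis isomer and the absolute one by chiral HPLC together with a Mosher ester or CD analysis.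

Step 10
Reactants: 13 cis-(3S,4S)-7-benzyloxy-3-(3-benzyloxy-2,4,5-trimethoxyphenyl)-8-methoxychroman-4-ol
Product: 15 (3S)-3-(3-hydroxy-2,4,5-trimethoxyphenyl)-8-methoxychroman-7-ol (CNP0201239.1), via debenzylated cis-4-ol 14 (not isolated)
Conditions: H2 (1–3 bar), 10% Pd/C, EtOH–AcOH 10:1, rt
Reagents that add atoms: none
Why: Heterogeneous benzylic hydrogenolysis: the two aryl benzyl ethers should fall first, after which the C4–OH bond, benzylic and activated by O1 (ortho) and the freed 7-OH (para), is cleaved, while C3 is not a reacting centre and keeps its configuration (descriptor still S) provided that only weak acid and room temperature are used so that no isoflav-3-ene forms, which is verified by comparing the enantiomeric purity of 15 with that of 13.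

## Compound list

1 | 2-methoxyresorcinol | COc1c(O)cccc1O | starting material
2 | 3-chloropropanoic acid | OC(=O)CCCl | starting material
3 | 3-chloro-1-(2,4-dihydroxy-3-methoxyphenyl)propan-1-one | O=C(CCCl)c1ccc(O)c(OC)c1O | intermediate
4 | 7-hydroxy-8-methoxychroman-4-one | O=C1CCOc2c1ccc(O)c2OC | intermediate
5 | 7-benzyloxy-8-methoxychroman-4-one | O=C1CCOc2c1ccc(OCc3ccccc3)c2OC | intermediate
6 | 2-hydroxy-3,4-dimethoxybenzaldehyde | COc1ccc(C=O)c(O)c1OC | starting material
7 | 2-benzyloxy-3,4-dimethoxybenzaldehyde | COc1ccc(C=O)c(OCc2ccccc2)c1OC | intermediate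
8 | 2-benzyloxy-3,4-dimethoxyphenyl formate (not isolated) | COc1ccc(OC=O)c(OCc2ccccc2)c1OC | intermediate
9 | 2-benzyloxy-3,4-dimethoxyphenol | COc1ccc(O)c(OCc2ccccc2)c1OC | intermediate
10 | 2-benzyloxy-6-bromo-3,4-dimethoxyphenol | COc1cc(Br)c(O)c(OCc2ccccc2)c1OC | intermediate
11 | 1-bromo-3-benzyloxy-2,4,5-trimethoxybenzene | COc1cc(Br)c(OC)c(OCc2ccccc2)c1OC | intermediate
12 | rac-7-benzyloxy-3-(3-benzyloxy-2,4,5-trimethoxyphenyl)-8-methoxychroman-4-one | O=C1C(c2cc(OC)c(OC)c(OCc3ccccc3)c2OC)COc2c1ccc(OCc1ccccc1)c2OC | intermediate
13 | cis-(3S,4S)-7-benzyloxy-3-(3-benzyloxy-2,4,5-trimethoxyphenyl)-8-methoxychroman-4-ol | O[C@H]1[C@@H](c2cc(OC)c(OC)c(OCc3ccccc3)c2OC)COc2c1ccc(OCc1ccccc1)c2OC | intermediate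
14 | (3S,4S)-3-(3-hydroxy-2,4,5-trimethoxyphenyl)-8-methoxychromane-4,7-diol (not isolated) | O[C@H]1[C@@H](c2cc(OC)c(OC)c(O)c2OC)COc2c1ccc(O)c2OC | intermediate
15 | (3S)-3-(3-hydroxy-2,4,5-trimethoxyphenyl)-8-methoxychroman-7-ol (CNP0201239.1) | COc1cc([C@H]2COc3c(ccc(O)c3OC)C2)c(OC)c(O)c1OC | target

## Step count and risks

Total step count: 10.
Longest linear sequence: 7 steps (steps 4–10, from 6). The ring-A branch from 1 takes 6 steps.

**Step 8 (α-arylation).**
- What may go wrong: ring C may open by retro-oxa-Michael elimination from the enolate. Oxidative addition or reductive elimination may be slow with the ortho-substituted, tetra-oxygenated bromide. The bromide may undergo competing hydrodebromination.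
- The fallback avoids enolate chemistry. It sets out from 1 and 11 and rejoins the route at 12.
- Acylation of 1 with acetic acid in BF3·OEt2 (85 °C) should give 2,4-dihydroxy-3-methoxyacetophenone F1.
- One equivalent of BnBr with K2CO3 in acetone should benzylate only the non-chelated hydroxyl, giving 4-benzyloxy-2-hydroxy-3-methoxyacetophenone F2.
- DMF dimethyl acetal (toluene, 95 °C) should give the enaminone F3. Iodine in CHCl3 at rt should then close it to 7-benzyloxy-3-iodo-8-methoxychromen-4-one F4.
- In parallel, Miyaura borylation of 11 (B2pin2, Pd(dppf)Cl2, KOAc, dioxane, 90 °C) should give the aryl pinacol boronate F5.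
- Suzuki–Miyaura coupling of F4 with F5 (Pd(OAc)2, SPhos, Na2CO3, dioxane–water, 70 °C) should give the dibenzyl isoflavone F6.
- 1,4-Reduction of F6 with L-Selectride (THF, −78 °C), followed by protonation of the enolate, leads to 12.

**Step 9 (key step).**
- What may go wrong: reduction may outrun the C3 epimerisation, so the process degrades to a plain kinetic resolution. Conversion of the donor-deactivated, hindered ketone may stall. The 2'-methoxy group may erode facial or cis selectivity.
- The fallback moves the stereo-defining event to an alkene hydrogenation. It sets out from 12 and rejoins the route at 15.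
- NaBH4 (MeOH–THF, 0 °C) should give the isoflavan-4-ol as a stereoisomer mixture F7.
- Acid-catalysed dehydration (PPTS, toluene, 70 °C) should give the achiral isoflav-3-ene F8.
- Ir-catalysed asymmetric hydrogenation of this trisubstituted 3-aryl-2H-chromene should give the (3S)-dibenzyl isoflavan F9. The conditions are a cationic Ir–phosphinooxazoline complex with BArF counter-ion, H2 at 50 bar and CH2Cl2, with the ligand antipode chosen by screening.
- Neutral hydrogenolysis of F9 (H2, Pd/C, EtOAc–EtOH) gives 15.

**Step 10 (hydrogenolysis).**
- What may go wrong: C4–O cleavage may stop short after debenzylation. Enantiomeric purity may be partly lost through dehydration (by way of the benzylic cation or the para-quinone methide) to the achiral isoflav-3-ene, followed by its unselective hydrogenation.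
- The fallback removes the carbinol by a radical path that cannot touch C3. It sets out from 13 and rejoins the route at 15.
- 1,1'-Thiocarbonyldiimidazole with DMAP (CH2Cl2, rt) should give the C4 imidazole-1-carbothioate F10, which is used without storage. F10 cannot undergo Chugaev syn elimination, because its only β-hydrogen (C3–H) lies anti to the C4–O bond.
- Barton–McCombie reduction (Bu3SnH, AIBN, toluene, 80 °C) should give the (3S)-dibenzyl isoflavan F9, the same compound as in the fallback to step 9.
- Neutral hydrogenolysis of F9 (H2, Pd/C, EtOAc–EtOH) gives 15.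

## Further compounds

F1 | step 8 | 2,4-dihydroxy-3-methoxyacetophenone | CC(=O)c1ccc(O)c(OC)c1O
F2 | step 8 | 4-benzyloxy-2-hydroxy-3-methoxyacetophenone | CC(=O)c1ccc(OCc2ccccc2)c(OC)c1O
F3 | step 8 | (E)-1-(4-benzyloxy-2-hydroxy-3-methoxyphenyl)-3-(dimethylamino)prop-2-en-1-one | CN(C)/C=C/C(=O)c1ccc(OCc2ccccc2)c(OC)c1O
F4 | step 8 | 7-benzyloxy-3-iodo-8-methoxychromen-4-one | O=c1c(I)coc2c1ccc(OCc1ccccc1)c2OC
F5 | step 8 | 2-(3-benzyloxy-2,4,5-trimethoxyphenyl)-4,4,5,5-tetramethyl-1,3,2-dioxaborolane | COc1cc(B2OC(C)(C)C(C)(C)O2)c(OC)c(OCc2ccccc2)c1OC
F6 | step 8 | 7-benzyloxy-3-(3-benzyloxy-2,4,5-trimethoxyphenyl)-8-methoxychromen-4-one | O=c1c(-c2cc(OC)c(OC)c(OCc3ccccc3)c2OC)coc2c1ccc(OCc1ccccc1)c2OC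
F7 | step 9 | 7-benzyloxy-3-(3-benzyloxy-2,4,5-trimethoxyphenyl)-8-methoxychroman-4-ol (stereoisomer mixture) | OC1C(c2cc(OC)c(OC)c(OCc3ccccc3)c2OC)COc2c1ccc(OCc1ccccc1)c2OC
F8 | step 9 | 7-benzyloxy-3-(3-benzyloxy-2,4,5-trimethoxyphenyl)-8-methoxy-2H-chromene | COc1cc(C2=Cc3ccc(OCc4ccccc4)c(OC)c3OC2)c(OC)c(OCc2ccccc2)c1OC
F9 | step 9 | (3S)-7-benzyloxy-3-(3-benzyloxy-2,4,5-trimethoxyphenyl)-8-methoxychroman | COc1cc([C@H]2COc3c(ccc(OCc4ccccc4)c3OC)C2)c(OC)c(OCc2ccccc2)c1OC
F10 | step 10 | O-[(3S,4S)-7-benzyloxy-3-(3-benzyloxy-2,4,5-trimethoxyphenyl)-8-methoxychroman-4-yl] 1H-imidazole-1-carbothioate | S=C(n1ccnc1)O[C@H]1[C@@H](c2cc(OC)c(OC)c(OCc3ccccc3)c2OC)COc2c1ccc(OCc1ccccc1)c2OC
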